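**Assumption:** the target (2,4-dihydroxy-6-pentadecylphenyl acetate) has no stereocentres or stereogenic double bonds, so it is achiral and the "single enantiomer" requirement is met trivially. The route has not been run; each step rests on well-known reaction types.

## Retrosynthetic overview

1. Target 12 ⇐ hydrogenolysis of the bis-benzyl ether 11; the acetate is already in place, so no selective acetylation of a triol is needed.
2. Aryl acetate C–O bond ⇐ Baeyer–Villiger oxidation of the 2,6-disubstituted acetophenone 9. This is the key step: the C-acetyl group becomes the O-acetyl group at a position fixed by the starting material.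
3. Aryl–C15 bond ⇐ B-alkyl Suzuki coupling of aryl triflate 5 with B-pentadecyl-9-BBN 8 (from 1-pentadecene). One phloroglucinol OH is replaced by the chain, with no Wittig/hydrogenation sequence.
4. Triflate 5 ⇐ phloroacetophenone 1, desymmetrised through its chelated ortho-OH.
5. Rings: none are formed. The benzene ring is bought intact in 1, which also supplies both acetate carbons.

## Route

**Step 1**
Reactants: 1, 2',4',6'-trihydroxyacetophenone (phloroacetophenone); 2, benzyl bromide
Product: 3, 1-[2,4-bis(benzyloxy)-6-hydroxyphenyl]ethanone
Conditions: BnBr (2.1 equiv), K2CO3 (2.2 equiv), DMF, 0 °C → rt, 12 h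
Reagents that add atoms: benzyl bromide, BrCc1ccccc1
Why: Williamson etherification; the 4-OH and one 2-OH are alkylated, while the remaining ortho-OH is hydrogen-bonded to the acetyl carbonyl and is too poorly nucleophilic to react with only about 2 equiv of BnBr.

**Step 2**
Reactants: 3, 1-[2,4-bis(benzyloxy)-6-hydroxyphenyl]ethanone; 4, trifluoromethanesulfonic anhydride
Product: 5, 2-acetyl-3,5-bis(benzyloxy)phenyl trifluoromethanesulfonate
Conditions: Tf2O (1.2 equiv), pyridine (3 equiv), CH2Cl2, 0 °C → rt
Reagents that add atoms: Tf2O, O=S(=O)(OS(=O)(=O)C(F)(F)F)C(F)(F)F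
Why: O-sulfonylation of the only free phenol; triflation of a phenol with pyridine at 0 °C is much faster than enol triflate formation from the methyl ketone.

**Step 3**
Reactants: 6, 1-pentadecene; 7, 9-borabicyclo[3.3.1]nonane (9-BBN)
Product: 8, B-pentadecyl-9-BBN (9-pentadecyl-9-borabicyclo[3.3.1]nonane), used in situ
Conditions: 9-BBN (0.5 M in THF, 1.0 equiv), 1-pentadecene (1.1 equiv), 0 °C → rt, 6 h
Reagents that add atoms: 9-BBN, [H]B1C2CCCC1CCC2 (the boron bicycle is carried in 8 and lost in step 4)
Why: anti-Markovnikov hydroboration of a terminal alkene gives the primary alkylborane only; the slight excess of alkene leaves no B–H to reduce the ketone in step 4.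

**Step 4**
Reactants: 5, 2-acetyl-3,5-bis(benzyloxy)phenyl trifluoromethanesulfonate; 8, B-pentadecyl-9-BBN (1.4 equiv)
Product: 9, 1-[2,4-bis(benzyloxy)-6-pentadecylphenyl]ethanone
Conditions: PdCl2(dppf)·CH2Cl2 (5 mol %), K3PO4 (3 equiv, 3 M aq), THF/DMF, 60 °C, 12 h
Reagents that add atoms: none (all product atoms come from 5 and 8)
Why: B-alkyl Suzuki–Miyaura sp2–sp3 coupling; the ortho-acetyl group activates the triflate toward oxidative addition, both benzyloxy groups are meta to it, and dppf suppresses β-hydride elimination.

**Step 5**
Reactants: 9, 1-[2,4-bis(benzyloxy)-6-pentadecylphenyl]ethanone; 10, meta-chloroperoxybenzoic acid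
Product: 11, 2,4-bis(benzyloxy)-6-pentadecylphenyl acetate
Conditions: mCPBA (1.5 equiv), TFA (0.2 equiv), CH2Cl2, 0 °C → rt, dark; Na2S2O3/NaHCO3 quench
Reagents that add atoms: mCPBA, OOC(=O)c1cccc(Cl)c1 (one oxygen)
Why: Baeyer–Villiger oxidation; the electron-rich, ortho,ortho'-disubstituted aryl group migrates far better than methyl from the Criegee intermediate, giving the aryl acetate rather than the methyl ester, and benzyl ethers and the alkyl chain are inert to the peracid.

**Step 6**
Reactants: 11, 2,4-bis(benzyloxy)-6-pentadecylphenyl acetate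
Product: 12, 2,4-dihydroxy-6-pentadecylphenyl acetate (target, CID 10091080)
Conditions: H2 (1 atm), 10% Pd/C, EtOAc, rt, 3 h; filter through Celite, concentrate below 30 °C
Reagents that add atoms: none
Why: catalytic hydrogenolysis of the two benzyl ethers under neutral, aprotic conditions leaves the aryl acetate intact and avoids base-promoted 1,2-acyl migration to the neighbouring phenol.

## Compound list

1 | 2',4',6'-trihydroxyacetophenone | CC(=O)c1c(O)cc(O)cc1O | starting material
2 | benzyl bromide | BrCc1ccccc1 | starting material (reagent)
3 | 1-[2,4-bis(benzyloxy)-6-hydroxyphenyl]ethanone | CC(=O)c1c(O)cc(OCc2ccccc2)cc1OCc1ccccc1 | intermediate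
4 | trifluoromethanesulfonic anhydride | O=S(=O)(OS(=O)(=O)C(F)(F)F)C(F)(F)F | starting material (reagent)
5 | 2-acetyl-3,5-bis(benzyloxy)phenyl trifluoromethanesulfonate | CC(=O)c1c(OS(=O)(=O)C(F)(F)F)cc(OCc2ccccc2)cc1OCc1ccccc1 | intermediate
6 | 1-pentadecene | CCCCCCCCCCCCCC=C | starting material
7 | 9-borabicyclo[3.3.1]nonane (9-BBN) | [H]B1C2CCCC1CCC2 | starting material (reagent)
8 | B-pentadecyl-9-BBN | CCCCCCCCCCCCCCCB1C2CCCC1CCC2 | intermediate (in situ)
9 | 1-[2,4-bis(benzyloxy)-6-pentadecylphenyl]ethanone | CCCCCCCCCCCCCCCc1cc(OCc2ccccc2)cc(OCc2ccccc2)c1C(C)=O | intermediate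
10 | meta-chloroperoxybenzoic acid | OOC(=O)c1cccc(Cl)c1 | starting material (reagent)
11 | 2,4-bis(benzyloxy)-6-pentadecylphenyl acetate | CCCCCCCCCCCCCCCc1cc(OCc2ccccc2)cc(OCc2ccccc2)c1OC(C)=O | intermediate
12 | 2,4-dihydroxy-6-pentadecylphenyl acetate | CCCCCCCCCCCCCCCc1cc(O)cc(O)c1OC(C)=O | target

## Summary

Total steps: 6.
Longest linear sequence: 5 (steps 1, 2, 4, 5, 6); step 3 is a one-step branch telescoped into step 4.

Three steps most likely to fail:

1. **Step 5, Baeyer–Villiger.** Risks are a sluggish reaction at the hindered ketone and peracid over-oxidation of the electron-rich ring. Fallback: run the sequence from 2,4,6-trihydroxybenzaldehyde instead, giving 2,4-bis(benzyloxy)-6-pentadecylbenzaldehyde. A Dakin oxidation (mCPBA, then mild methanolysis of the formate) gives the phenol, which is the only free OH and is acetylated with Ac2O/pyridine before hydrogenolysis.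

2. **Step 4, B-alkyl Suzuki coupling.** Risks are triflate hydrolysis back to phenol 3 and β-hydride elimination or protodeboronation. Fallback: Sonogashira coupling of 5 with 1-pentadecyne (sp2–sp bond, no β-hydrogens on the metal). The alkyne is carried through the Baeyer–Villiger step and is saturated in the final H2/Pd-C step along with debenzylation.

3. **Step 6, debenzylation.** Risks are acyl migration to the adjacent phenol or partial deacetylation on the catalyst or during work-up. Fallback: change the protecting-group strategy to MOM ethers from step 1 (MOMCl/i-Pr2NEt, with a NaHCO3-buffered Baeyer–Villiger) and unmask with anhydrous acid (TMSBr, CH2Cl2, −30 °C), conditions under which base-catalysed acyl migration does not occur.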